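**Assumption:** the named enantiomers of the two chiral catalysts give the configurations stated (Si-face alkyl delivery to the β-carbon of enone 6; Re-face attack on the ketone of 10, i.e. the mirror image of the outcome reported for the (S,S)-catalyst); if a first run shows the opposite sense, the antipodal ligand is used.

Numbering used below: C1 lactone C=O, C2 CH2, C3 hemiketal carbon, C4 C(Me)–O, C5 CH2, C6 C(Me)–OO, C7, C8 CH(Me), C9–C11, C12(Me)=C13, C14 benzylic CH2. The target is (3R,4R,6R,8R,12E).

## Retrosynthetic overview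

1. Ring B (1,2-dioxane) is closed last: the C3–O bond forms by peroxyhemiketalisation of a C6 tertiary hydroperoxide onto the tetronic acid C3 carbonyl; the hydroperoxide comes from O2 capture by the C6 radical of alkene 13.
2. Ring A (γ-lactone, as a tetronic acid) is closed before that: C2–C3 bond by Claisen/Dieckmann closure of the α-acetoxy ester 12.
3. The C4–C5 bond and C4 come from a catalytic asymmetric carbonyl-ene reaction of methyl pyruvate with diene 9.
4. Diene 9 comes from ketone 8; C8 is set by asymmetric conjugate addition of Grignard 7 to pentenone; the E-trisubstituted alkene comes from carboalumination/benzylation of pentynol.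
5. Ring order: lactone (step 6), then 1,2-dioxane (step 7).

## Route

Step 1
Reactants: 1 pent-4-yn-1-ol; 2 benzyl chloride
Product: 4 (4E)-4-methyl-6-phenylhex-4-en-1-ol, via alkenylalane 3 (not isolated)
Conditions: AlMe3 (3 equiv), Cp2ZrCl2 (0.25 equiv), CH2Cl2, 0 °C to rt; then 2 (1.3 equiv), Pd(PPh3)4 (3 mol%), THF, rt; aq. HCl
Reagents that add atoms: trimethylaluminium C[Al](C)C
Why: Negishi zirconium-catalysed carboalumination adds Me and Al syn with Al on the terminal carbon, and the alkenylalane is benzylated with retention by zerovalent palladium-catalysed cross-coupling, so only the E trisubstituted alkene (C12=C13) forms.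

Step 2
Reactants: 4 (4E)-4-methyl-6-phenylhex-4-en-1-ol
Product: 5 [(2E)-6-bromo-3-methylhex-2-en-1-yl]benzene
Conditions: CBr4, PPh3, CH2Cl2, 0 °C
Reagents that add atoms: tetrabromomethane BrC(Br)(Br)Br
Why: The Appel reaction converts the primary alcohol to the bromide under neutral conditions that leave the skipped aryl alkene untouched.

Step 3
Reactants: 5 [(2E)-6-bromo-3-methylhex-2-en-1-yl]benzene; 6 (3E)-pent-3-en-2-one
Product: 8 (4R,8E)-4,8-dimethyl-10-phenyldec-8-en-2-one, via Grignard reagent 7 (not isolated)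
Conditions: Mg, Et2O, reflux; CuBr·SMe2 (5 mol%), (S)-1-[(Rp)-2-(diphenylphosphino)ferrocenyl]ethyldicyclohexylphosphine (6 mol%), tBuOMe, −75 °C, 6 added over 2 h; then H2O
Reagents that add atoms: none
Why: Copper-catalysed asymmetric conjugate addition of an alkylmagnesium bromide to an acyclic E-enone (Feringa type), in which the chiral ferrocenyl diphosphine–CuBr complex delivers the alkyl group to one face of the β-carbon and so sets C8 as R (expected ≥90% ee; the remote alkene is inert).

Step 4
Reactants: 8 (4R,8E)-4,8-dimethyl-10-phenyldec-8-en-2-one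
Product: 9 [(2E,7R)-3,7,9-trimethyldeca-2,9-dien-1-yl]benzene
Conditions: Ph3PCH3Br, KOtBu, THF, 0 °C to rt
Reagents that add atoms: methyltriphenylphosphonium bromide [Br-].C[P+](c1ccccc1)(c1ccccc1)c1ccccc1
Why: Wittig methylenation of an unhindered methyl ketone; the stereocentre is β to the carbonyl and cannot epimerise.

Step 5
Reactants: 9 [(2E,7R)-3,7,9-trimethyldeca-2,9-dien-1-yl]benzene; 10 methyl pyruvate
Product: 11 methyl (2R,6R,10E)-2-hydroxy-2,6,10-trimethyl-4-methylidene-12-phenyldodec-10-enoate
Conditions: [Cu((R,R)-tBu-box)](SbF6)2 (10 mol%; tBu-box = 2,2'-(propane-2,2-diyl)bis(4-tert-butyl-4,5-dihydrooxazole)), 10 (1.2 equiv), CH2Cl2, 40 °C, 48 h; chromatography on AgNO3-impregnated silica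
Reagents that add atoms: none
Why: Enantioselective carbonyl-ene reaction (Evans type) in which pyruvate chelates the C2-symmetric divalent copper bis(oxazoline) complex and the terminal CH2 of the 1,1-disubstituted alkene attacks the exposed Re face of the ketone, forming C4–C5 and setting C4 as R, while the hindered trisubstituted alkene does not compete.

Step 6
Reactants: 11 methyl (2R,6R,10E)-2-hydroxy-2,6,10-trimethyl-4-methylidene-12-phenyldodec-10-enoate
Product: 13 (5R)-4-hydroxy-5-methyl-5-[(4R,8E)-4,8-dimethyl-2-methylidene-10-phenyldec-8-en-1-yl]furan-2(5H)-one, via acetate 12 (not isolated)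
Conditions: LiN(SiMe3)2 (1.05 equiv), THF, −78 °C; AcCl (1.1 equiv), −78 to 0 °C; LiN(SiMe3)2 (2.5 equiv), −78 °C to rt; 1 M aq. HCl
Reagents that add atoms: acetyl chloride CC(Cl)=O
Why: O-Acetylation of the lithium alkoxide followed by Dieckmann (intramolecular Claisen) condensation of the acetate enolate onto the neighbouring methyl ester closes ring A as the tetronic acid, mirroring the polyketide Claisen/lactonisation, and the quaternary C4 cannot epimerise.

Step 7
Reactants: 13 (5R)-4-hydroxy-5-methyl-5-[(4R,8E)-4,8-dimethyl-2-methylidene-10-phenyldec-8-en-1-yl]furan-2(5H)-one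
Product: 17 (3R,4aR,7aR)-7a-hydroxy-3,4a-dimethyl-3-[(2R,6E)-2,6-dimethyl-8-phenyloct-6-en-1-yl]tetrahydro-3H-furo[3,2-c][1,2]dioxin-6(4H)-one, via trimethylsilyl tetronate 14 (not isolated), via triethylsilyl peroxide 15 (not isolated), via hydroperoxide 16 (not isolated)
Conditions: N,O-bis(trimethylsilyl)acetamide (1.2 equiv), ClCH2CH2Cl, rt, 30 min; Co(thd)2 (10 mol%; thd = 2,2,6,6-tetramethylheptane-3,5-dionate), Et3SiH (2 equiv), O2 (1 atm), rt, stopped when the terminal alkene is consumed; then 1 M aq. HCl/THF, 0 °C; preparative HPLC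
Reagents that add atoms: dioxygen O=O
Why: Mukaiyama–Isayama cobalt-catalysed hydrogen-atom-transfer hydroperoxidation gives the tertiary C6 radical from the more reactive 1,1-disubstituted alkene (isopropenyl-type alkenes react ahead of trisubstituted ones), the radical captures O2, and on acidic desilylation the C6–OOH adds to the C3 carbonyl carbon of the tetronic acid to close ring B as the cis-fused peroxyhemiketal, so C3 follows C4 under thermodynamic control, whereas C6 forms without control (about 1:1) and the (6R) epimer is isolated by HPLC.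

## Compound list

1 | pent-4-yn-1-ol | C#CCCCO | starting material
2 | benzyl chloride | ClCc1ccccc1 | starting material
3 | [(1E)-5-(dimethylalumanyloxy)-2-methylpent-1-en-1-yl]dimethylalumane | C[Al](C)/C=C(\C)CCCO[Al](C)C | intermediate
4 | (4E)-4-methyl-6-phenylhex-4-en-1-ol | OCCC/C(C)=C/Cc1ccccc1 | intermediate
5 | [(2E)-6-bromo-3-methylhex-2-en-1-yl]benzene | BrCCC/C(C)=C/Cc1ccccc1 | intermediate
6 | (3E)-pent-3-en-2-one | C/C=C/C(C)=O | starting material
7 | [(4E)-4-methyl-6-phenylhex-4-en-1-yl]magnesium bromide | Br[Mg]CCC/C(C)=C/Cc1ccccc1 | intermediate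
8 | (4R,8E)-4,8-dimethyl-10-phenyldec-8-en-2-one | C/C(=C\Cc1ccccc1)CCC[C@@H](C)CC(C)=O | intermediate
9 | [(2E,7R)-3,7,9-trimethyldeca-2,9-dien-1-yl]benzene | C/C(=C\Cc1ccccc1)CCC[C@@H](C)CC(C)=C | intermediate
10 | methyl pyruvate | COC(=O)C(C)=O | starting material
11 | methyl (2R,6R,10E)-2-hydroxy-2,6,10-trimethyl-4-methylidene-12-phenyldodec-10-enoate | C/C(=C\Cc1ccccc1)CCC[C@@H](C)CC(=C)C[C@@](C)(O)C(=O)OC | intermediate
12 | methyl (2R,6R,10E)-2-(acetyloxy)-2,6,10-trimethyl-4-methylidene-12-phenyldodec-10-enoate | C/C(=C\Cc1ccccc1)CCC[C@@H](C)CC(=C)C[C@@](C)(OC(C)=O)C(=O)OC | intermediate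
13 | (5R)-4-hydroxy-5-methyl-5-[(4R,8E)-4,8-dimethyl-2-methylidene-10-phenyldec-8-en-1-yl]furan-2(5H)-one | C/C(=C\Cc1ccccc1)CCC[C@@H](C)CC(=C)C[C@@]1(C)OC(=O)C=C1O | intermediate
14 | (5R)-5-methyl-5-[(4R,8E)-4,8-dimethyl-2-methylidene-10-phenyldec-8-en-1-yl]-4-[(trimethylsilyl)oxy]furan-2(5H)-one | C/C(=C\Cc1ccccc1)CCC[C@@H](C)CC(=C)C[C@@]1(C)OC(=O)C=C1O[Si](C)(C)C | intermediate
15 | (5R)-5-methyl-4-[(trimethylsilyl)oxy]-5-{(2R,4R,8E)-2,4,8-trimethyl-10-phenyl-2-[(triethylsilyl)peroxy]dec-8-en-1-yl}furan-2(5H)-one (formed together with its 2S epimer) | C/C(=C\Cc1ccccc1)CCC[C@@H](C)C[C@](OO[Si](CC)(CC)CC)(C)C[C@@]1(C)OC(=O)C=C1O[Si](C)(C)C | intermediate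
16 | (5R)-5-[(2R,4R,8E)-2-hydroperoxy-2,4,8-trimethyl-10-phenyldec-8-en-1-yl]-4-hydroxy-5-methylfuran-2(5H)-one | C/C(=C\Cc1ccccc1)CCC[C@@H](C)C[C@](OO)(C)C[C@@]1(C)OC(=O)C=C1O | intermediate
17 | (3R,4aR,7aR)-7a-hydroxy-3,4a-dimethyl-3-[(2R,6E)-2,6-dimethyl-8-phenyloct-6-en-1-yl]tetrahydro-3H-furo[3,2-c][1,2]dioxin-6(4H)-one (CNP0361739.2) | C/C(=C\Cc1ccccc1)CCC[C@@H](C)C[C@]1(C)C[C@@]2(C)OC(=O)C[C@@]2(O)OO1 | target

## Step count and risks

Total step count: 7. Longest linear sequence: 7 (1 → 4 → 5 → 8 → 9 → 11 → 13 → 17).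

**Step 7 (most at risk).**
- The silyl tetronate may interfere with the cobalt catalyst.
- Hydrogen-atom transfer may partly reach the C12=C13 alkene.
- C6 is not controlled, so at best about half of the material is the (6R) epimer.
- Closure depends on the ring–chain balance favouring the peroxyhemiketal.

Fallback: install the peroxide before the acidic tetronic acid exists and close both rings in the last pot. It sets out from 11, which is acetylated (Ac2O, DMAP, Et3N) and isolated as 12. Peroxidation of 12 with Co(thd)2, Et3SiH and O2 gives methyl (2R,4R,6R,10E)-2-(acetyloxy)-2,4,6,10-tetramethyl-12-phenyl-4-[(triethylsilyl)peroxy]dodec-10-enoate F1, a neutral compound that can be separated from its 4S epimer at this stage. Dieckmann closure with LiN(SiMe3)2 at −78 °C and an aqueous HCl quench then give the hydroperoxy tetronic acid, so the fallback comes back at 16, which closes to 17.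

**Step 5.**
- Hydrogen may be transferred from C7 instead of the methyl group, giving trisubstituted alkene isomers.
- A second ene reaction on the product alkene is possible.
- The cationic copper complex may isomerise the skipped aryl alkene.

Fallback: replace the ene reaction by a catalytic asymmetric Mukaiyama aldol. It sets out from 8, which is converted with LiN(iPr)2 and Me3SiCl into the kinetic enol ether trimethyl{[(4R,8E)-4,8-dimethyl-10-phenyldeca-1,8-dien-2-yl]oxy}silane F2. Addition of F2 to 10 under the same copper bis(oxazoline) catalyst, followed by acidic work-up, gives methyl (2R,6R,10E)-2-hydroxy-2,6,10-trimethyl-4-oxo-12-phenyldodec-10-enoate F3. Non-basic methylenation of the ketone (Zn, CH2Br2, TiCl4) brings the route back at 11.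

**Step 3.**
- Enantioselectivity with a β-methyl enone and a functionalised Grignard reagent is less documented than the reverse pairing.
- Commercial 6 must be freed of mesityl oxide before use.

Fallback: exchange the roles of nucleophile and acceptor. It sets out from 5 (as its Grignard reagent 7), which is formylated with DMF to (5E)-5-methyl-7-phenylhept-5-enal F4. Wittig reaction with Ph3P=CHC(O)CH3 gives (3E,8E)-8-methyl-10-phenyldeca-3,8-dien-2-one F5. Conjugate addition of MeMgBr with CuBr·SMe2 and the mirror-image ferrocenyl diphosphine (methyl and chain have exchanged roles) comes back at 8.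

## Further compounds

F1 | step 7 | methyl (2R,4R,6R,10E)-2-(acetyloxy)-2,4,6,10-tetramethyl-12-phenyl-4-[(triethylsilyl)peroxy]dodec-10-enoate | C/C(=C\Cc1ccccc1)CCC[C@@H](C)C[C@](OO[Si](CC)(CC)CC)(C)C[C@@](C)(OC(C)=O)C(=O)OC
F2 | step 5 | trimethyl{[(4R,8E)-4,8-dimethyl-10-phenyldeca-1,8-dien-2-yl]oxy}silane | C/C(=C\Cc1ccccc1)CCC[C@@H](C)CC(=C)O[Si](C)(C)C
F3 | step 5 | methyl (2R,6R,10E)-2-hydroxy-2,6,10-trimethyl-4-oxo-12-phenyldodec-10-enoate | C/C(=C\Cc1ccccc1)CCC[C@@H](C)CC(=O)C[C@@](C)(O)C(=O)OC
F4 | step 3 | (5E)-5-methyl-7-phenylhept-5-enal | O=CCCC/C(C)=C/Cc1ccccc1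
F5 | step 3 | (3E,8E)-8-methyl-10-phenyldeca-3,8-dien-2-one | CC(=O)/C=C/CCC/C(C)=C/Cc1ccccc1
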